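The readings are simulated with constants of no real substance, noise included.

The pitfall in a flask with a protic impurity is to count the whole charge as target on offer, when the impurity can take its equal in starting material. I therefore reckon with the cap: the share of the charge left for target and its over-reaction product after the impurity has taken its equal, one minus [impurity]/[starting material] at the start.

| flask | starting material | protic impurity | temperature | remark | time |
|---|---|---|---|---|---|
| gamma | 0.30 M | 0.30 M | 70 °C | run made earlier |  |
| alpha | 1.2 M | 0.30 M | 90 °C | run made earlier |  |
| theta | 0.60 M | 0.15 M | 70 °C | run made earlier |  |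
| north | 0.60 M | 0.300 M | 90 °C |  | 6.0 h |
| west | 0.60 M | 0.300 M | 75 °C |  | 6.0 h |
| east | 0.60 M | 0.300 M | 105 °C |  | 6.0 h |

- gamma (time / h: target / %, starting material / %): 1.33: 0, 80.0; 2.00: 0, 72.6; 2.50: 0, 68.1; 4.00: 0.8, 56.6; 6.00: 0.2, 46.0; 10.0: 0.5, 34.1; 15.0: 0, 25.7
- alpha (time / h: target / %, starting material / %): 0.833: 0.4, 75.4; 1.50: 4.1, 71.4; 2.50: 25.8, 48.6; 3.00: 45.3, 27.8; 4.00: 67.1, 5.3; 5.00: 69.2, 0.3; 6.00: 66.2, 0.1
- theta (time / h: target / %, starting material / %): 1.33: 0.2, 90.5; 2.50: 0, 86.6; 4.00: 0.7, 81.5; 8.00: 2.0, 75.8; 15.0: 8.0, 68.2

(scatter of a reading: 0.5 percentage points)

1. the flask with the highest amount of target, in percent of the starting material charged ("all alike" if they lie within 1.5 percentage points) (north / west / east / all alike)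
2. final target, as a percentage of the starting material charged, in north
3. final target, as a percentage of the starting material charged, in west
4. final target, as a percentage of the starting material charged, in east

- the analysis behind the earlier runs scatters by 0.5 percentage points, standard deviation
- what may be going on: starting material + target -> 2 target; starting material -> target; starting material + protic impurity -> quenched substrate; target -> over-reaction product

The earlier runs test the cap. In gamma it is 0%, and the target reading of 0.8% at 4.00 h is its highest. In alpha it is 75.0%, but the reading at 5.00 h is 69.2%. So I go round again: alpha's tail gives a loss of 0.0443 /h, and ageing the cap from mid-rise at 3.00 h gives 68.6%, close to that reading.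

North, west and east share a cap of 50.0%, with the impurity as limiting reagent of the quench. For east at 105 °C I guess the loss rises by a factor 3 to 0.133 /h, and that the target stands for 3.00 h, which leaves 33.6%. The factor is the weak link, since no run measures the loss above 90 °C. Reforged as 2 to 4, it gives 38.3% down to 29.4%. I set no figure for north or west, whose rise I have not timed.

The forecast names east, with 21% (12% to 33%) in north, 1.5% (0.7% to 3.5%) in west and 29% (20% to 38%) in east, lower than my 33.6%, and it sets its east loss “with Ea unmeasured”.

The flasks give 19.1% in north, 0.881% in west and 28.1% in east, so east leads and the forecast stands.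

    starting material + target → 2 target (k = 7.00 × 10⁻⁴ /M/s, Ea = 72.0 kJ/mol)
    starting material → target (k = 1.00 × 10⁻⁶ /s, Ea = 122 kJ/mol)
    starting material + protic impurity → quenched substrate (k = 9.10 × 10⁻⁴ /M/s, Ea = 85.0 kJ/mol)
    target → over-reaction product (k = 9.60 × 10⁻⁶ /s, Ea = 116 kJ/mol)
    (constants at 90 °C)

In east, taking away the over-reaction step returns the target to 50.0%, the cap, so that step accounts for 22 percentage points, a part of what separates the target from the charge. The forecast's order would turn with the hour of the reading: at 60.0 h west holds 38.6% against 0.881% at 6.0 h, above north at 7.94% and east at 0.00542%. West's recipe with 2.4 M of starting material has a cap of 87.5%, and that flask gives 83.7% target at 6.00 h.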